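**Assumption:** the SMILES is read as the normal-series labdane (5S,7S,8R,9R,10S), i.e. 7β-acetoxy, 8β-hydroxy (8α-methyl), 9β side chain, 13E. Acyclic compounds use geranylgeraniol numbering (C1 = CH2O); bicyclic compounds use labdane numbering.

**Retrosynthetic overview**
1. Target 12 ⇐ 15-acetate 11, by enzymatic removal of the primary acetate only.
2. 11 ⇐ acyclic (8S)-8-acetoxygeranylgeranyl acetate 9, by one acid-induced cation–olefin bicyclisation (ring A first, then ring B). The allylic acetate ends the cascade: it becomes the 7β-acetate and its carbonyl oxygen becomes the 8β-hydroxyl. The single stereocentre of 9 sets C5, C8, C9 and C10.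
3. 9 ⇐ enone 7 (CBS reduction, acetylation) ⇐ racemic alcohol 6 ⇐ geranylbarium chloride 5 + 8-oxogeranyl acetate 3 (C8–C9 bond).
4. 3 ⇐ geranyl acetate 1 (allylic oxidation); 5 ⇐ geranyl chloride 4.

**Route**

Step 1
Reactants: 1 geranyl acetate
Product: 3 (2E,6E)-3,7-dimethyl-8-oxoocta-2,6-dien-1-yl acetate, via 8-hydroxygeranyl acetate 2 (not isolated)
Conditions: SeO2 (0.1 equiv), t-BuOOH (2 equiv), salicylic acid (0.1 equiv), CH2Cl2, 25 °C; then MnO2 (10 equiv), CH2Cl2, 25 °C
Reagents that add atoms: tert-butyl hydroperoxide, CC(C)(C)OO (the new oxygen atom, relayed by SeO2, O=[Se]=O)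
Why: Riley–Sharpless allylic oxidation; SeO2 attacks the remote trisubstituted alkene (the 2,3-alkene is deactivated by the allylic acetate) by ene reaction and [2,3]-shift at the (E)-methyl group, so the 6E geometry is kept, and MnO2 then oxidises only the allylic alcohol to the enal.

Step 2
Reactants: 4 geranyl chloride; 3 (2E,6E)-3,7-dimethyl-8-oxoocta-2,6-dien-1-yl acetate
Product: 6 racemic (2E,6E,10E)-8-hydroxy-3,7,11,15-tetramethylhexadeca-2,6,10,14-tetraen-1-yl acetate, via geranylbarium chloride 5 (not isolated)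
Conditions: BaI2, LiC12H10 (lithium biphenylide, 2 equiv), THF, 25 °C; 4, −78 °C; 3 (0.9 equiv), −78 °C, 30 min; H2O
Reagents that add atoms: none
Why: Yamamoto allylbarium addition; the reagent made at −78 °C from active zerovalent barium keeps its E geometry and adds to the aldehyde through its α-carbon (1,2-addition to the enal), much faster at −78 °C than it attacks the acetate; the new carbinol centre is formed racemic.

Step 3
Reactants: 6 racemic (2E,6E,10E)-8-hydroxy-3,7,11,15-tetramethylhexadeca-2,6,10,14-tetraen-1-yl acetate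
Product: 7 (2E,6E,10E)-3,7,11,15-tetramethyl-8-oxohexadeca-2,6,10,14-tetraen-1-yl acetate
Conditions: MnO2 (15 equiv), CH2Cl2, 25 °C
Reagents that add atoms: none
Why: MnO2 oxidises only the allylic secondary alcohol, under neutral conditions that leave the skipped 10,11-alkene out of conjugation.

Step 4
Reactants: 7 (2E,6E,10E)-3,7,11,15-tetramethyl-8-oxohexadeca-2,6,10,14-tetraen-1-yl acetate
Product: 8 (2E,6E,8S,10E)-8-hydroxy-3,7,11,15-tetramethylhexadeca-2,6,10,14-tetraen-1-yl acetate
Conditions: (R)-Me-CBS oxazaborolidine (C18H20BNO, 0.2 equiv), catecholborane (1.5 equiv), toluene, −78 °C; H2O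
Reagents that add atoms: none
Why: Corey–Bakshi–Shibata reduction; the ketone binds boron anti to its larger α-methylalkenyl arm, so the (R)-catalyst delivers hydride to the Re face and gives the (S)-carbinol by 1,2-reduction, with the ester untouched at −78 °C.

Step 5
Reactants: 8 (2E,6E,8S,10E)-8-hydroxy-3,7,11,15-tetramethylhexadeca-2,6,10,14-tetraen-1-yl acetate
Product: 9 (2E,6E,8S,10E)-3,7,11,15-tetramethylhexadeca-2,6,10,14-tetraene-1,8-diyl diacetate
Conditions: Ac2O, Et3N, 4-(dimethylamino)pyridine (0.05 equiv), CH2Cl2, 0 °C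
Reagents that add atoms: acetic anhydride, CC(=O)OC(C)=O
Why: Nucleophile-catalysed O-acylation of the secondary allylic alcohol; no bond to the stereocentre is broken, so it stays S.

Step 6
Reactants: 9 (2E,6E,8S,10E)-3,7,11,15-tetramethylhexadeca-2,6,10,14-tetraene-1,8-diyl diacetate
Product: 11 (5S,7S,8R,9R,10S)-7-acetoxy-8-hydroxylabd-13E-en-15-yl acetate, via 7β,8β-acetoxonium ion 10 (not isolated)
Conditions: SnCl4 (2.5 equiv), CF3CO2H (1 equiv), CH2Cl2 (0.01 M), −78 °C; then aq. NaHCO3/THF, −78 to 0 °C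
Reagents that add atoms: water, O
Why: Proposed new method: protonation of the most electron-rich terminal alkene starts a chair–chair cation–olefin bicyclisation in which the E,E-alkenes give the trans ring fusion and the equatorial C9 side chain (Stork–Eschenmoser); the C8 stereocentre of 9 (C7 of the product) chooses the face, because the σ-acceptor C–OAc bond, whose carbonyl is tied up by SnCl4 while the C–C bonds form, is expected to lie in the plane of the reacting 6,7-alkene (equatorial in the ring-B chair) and leave the C–H bond aligned with the developing C8 cation, which fixes C5, C9 and C10 as S, R and S; the tertiary C8 cation is then trapped by the carbonyl oxygen of this equatorial 7β-acetate, which can only close the cis-fused 1,3-dioxolan-2-ylium ring of 10 (oxygen axial on the β face of C8, methyl equatorial), and any 8-alkene or 8-chloride formed on the way re-ionises under SnCl4 and drains into the same stabilised ion; water opens 10 at its cationic carbon (as in the last stage of a Woodward cis-hydroxylation) and the acetyl group settles on the secondary equatorial O7; closest known chemistry is the acid-induced cyclisation of farnesyl acetate terminated by its own acetate (drimane-8,11-diol 11-acetate) and Winstein neighbouring acetoxy participation through cis-fused acetoxonium ions.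

Step 7
Reactants: 11 (5S,7S,8R,9R,10S)-7-acetoxy-8-hydroxylabd-13E-en-15-yl acetate
Product: 12 (5S,7S,8R,9R,10S)-7-acetoxylabd-13E-ene-8,15-diol
Conditions: immobilised Candida antarctica lipase B, n-BuOH (5 equiv), t-BuOMe, 30 °C
Reagents that add atoms: none
Why: Lipase-catalysed transesterification; the enzyme accepts the unhindered primary allylic acetate but not the secondary acetate next to the quaternary C8, so only the 15-acetate is passed to butanol and no stereocentre is touched.

**Compound list**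
1 | geranyl acetate, (2E)-3,7-dimethylocta-2,6-dien-1-yl acetate | CC(C)=CCC/C(C)=C/COC(C)=O | starting material
2 | 8-hydroxygeranyl acetate, (2E,6E)-8-hydroxy-3,7-dimethylocta-2,6-dien-1-yl acetate | OC/C(C)=C/CC/C(C)=C/COC(C)=O | intermediate
3 | (2E,6E)-3,7-dimethyl-8-oxoocta-2,6-dien-1-yl acetate | O=C/C(C)=C/CC/C(C)=C/COC(C)=O | intermediate
4 | geranyl chloride, (2E)-1-chloro-3,7-dimethylocta-2,6-diene | CC(C)=CCC/C(C)=C/CCl | starting material
5 | geranylbarium chloride | CC(C)=CCC/C(C)=C/C[Ba]Cl | intermediate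
6 | racemic (2E,6E,10E)-8-hydroxy-3,7,11,15-tetramethylhexadeca-2,6,10,14-tetraen-1-yl acetate | CC(C)=CCC/C(C)=C/CC(O)/C(C)=C/CC/C(C)=C/COC(C)=O | intermediate
7 | (2E,6E,10E)-3,7,11,15-tetramethyl-8-oxohexadeca-2,6,10,14-tetraen-1-yl acetate | CC(C)=CCC/C(C)=C/CC(=O)/C(C)=C/CC/C(C)=C/COC(C)=O | intermediate
8 | (2E,6E,8S,10E)-8-hydroxy-3,7,11,15-tetramethylhexadeca-2,6,10,14-tetraen-1-yl acetate | CC(C)=CCC/C(C)=C/C[C@H](O)/C(C)=C/CC/C(C)=C/COC(C)=O | intermediate
9 | (2E,6E,8S,10E)-3,7,11,15-tetramethylhexadeca-2,6,10,14-tetraene-1,8-diyl diacetate | CC(C)=CCC/C(C)=C/C[C@H](OC(C)=O)/C(C)=C/CC/C(C)=C/COC(C)=O | intermediate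
10 | 7β,8β-acetoxonium ion, the 2-methyl-1,3-dioxolan-2-ylium ion cis-fused at C7–C8 of (5S,7S,8R,9R,10S)-labd-13E-en-15-yl acetate | C[C+]3O[C@H]1C[C@H]2C(C)(C)CCC[C@]2(C)[C@@H](CC/C(C)=C/COC(C)=O)[C@@]1(C)O3 | intermediate
11 | (5S,7S,8R,9R,10S)-7-acetoxy-8-hydroxylabd-13E-en-15-yl acetate (7β-OAc, 8β-OH, 8α-CH3) | CC(=O)O[C@H]1C[C@H]2C(C)(C)CCC[C@]2(C)[C@@H](CC/C(C)=C/COC(C)=O)[C@@]1(C)O | intermediate
12 | (5S,7S,8R,9R,10S)-7-acetoxylabd-13E-ene-8,15-diol, CNP0499846.1 | CC(=O)O[C@H]1C[C@H]2C(C)(C)CCC[C@]2(C)[C@@H](CC/C(C)=C/CO)[C@@]1(C)O | target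

**Step count**
Total: 7 steps. Longest linear sequence: 7 steps (1 to 12); geranyl chloride 4 enters at step 2 without prior steps.

**Steps most likely to fail, with fallbacks**

Step 6. The acetate may instead assist ring closure from an axial position, anti to the incoming C10 (a real possibility, since anti assistance is the usual mode for a neighbouring acetoxy group). That would give the 7α,8α-diastereomer in the antipodal ring series. The secondary allylic acetate may also ionise under SnCl4. The fallback takes the oxygen out of the cyclisation and brings both oxygens in afterwards by a Woodward cis-hydroxylation. It sets out from 2 (isolated this time: NaBH4 is added to the crude SeO2 oxidation mixture of 1) and from 5. CBr4, PPh3, CH2Cl2, 0 °C gives (2E,6E)-8-bromo-3,7-dimethylocta-2,6-dien-1-yl acetate F1. α,α′-Selective allyl–allyl coupling of F1 with 5 (THF, −78 °C) gives (2E,6E,10E)-geranylgeranyl acetate F2. Proton-initiated bicyclisation of F2 with the chiral Lewis-acid-assisted Brønsted acid (R)-2-hydroxy-2′-(2-fluorobenzyloxy)-1,1′-binaphthyl·SnCl4 (toluene, −78 °C, completed with CF3CO2H·SnCl4) gives (5S,9S,10S)-labda-7,13E-dien-15-yl acetate F3 together with (5S,9S,10S)-labda-8(17),13E-dien-15-yl acetate F4. Co(C16H14N2O2)Cl (cobalt salen chloride) with PhSiH3 moves the exocyclic alkene of F4 into the ring by hydrogen-atom transfer and so converts it to F3. I2, AgOAc, AcOH, then H2O at 90 °C puts iodonium on the open α face of the 7-ene; acetate opens it at C8 from the β face and then displaces the 7α-iodide with inversion. This gives the same ion 10, which is hydrolysed to 11, where the fallback rejoins the route.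

Step 2. The barium reagent may attack the acetate or add through its γ-carbon. The fallback carries the primary oxygen as a silyl ether through the organometallic step. It sets out from 3. K2CO3, MeOH gives (2E,6E)-8-hydroxy-2,6-dimethylocta-2,6-dienal F5. TBDPSCl, imidazole gives (2E,6E)-8-(tert-butyldiphenylsilyloxy)-2,6-dimethylocta-2,6-dienal F6. Addition of 5 (THF, −78 °C) gives racemic (2E,6E,10E)-1-(tert-butyldiphenylsilyloxy)-3,7,11,15-tetramethylhexadeca-2,6,10,14-tetraen-8-ol F7. Bu4NF, THF gives racemic (2E,6E,10E)-3,7,11,15-tetramethylhexadeca-2,6,10,14-tetraene-1,8-diol F8. Candida antarctica lipase B with vinyl acetate acetylates only the primary hydroxyl and returns 6.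

Step 7. The lipase may not distinguish the two acetates cleanly, or may not accept the substrate. The fallback replaces selective deacetylation by full deacetylation and selective re-acetylation. It sets out from 11. K2CO3, MeOH gives (5S,7S,8R,9R,10S)-labd-13E-ene-7,8,15-triol F9. TBSCl, imidazole, CH2Cl2, 0 °C silylates only the primary allylic hydroxyl and gives (5S,7S,8R,9R,10S)-15-(tert-butyldimethylsilyloxy)labd-13E-ene-7,8-diol F10. Ac2O, pyridine, 4-(dimethylamino)pyridine acetylates the secondary 7-hydroxyl (the tertiary 8-hydroxyl does not react) and gives (5S,7S,8R,9R,10S)-7-acetoxy-15-(tert-butyldimethylsilyloxy)labd-13E-en-8-ol F11. HF·pyridine, THF, 0 °C frees C15 and gives 12.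

Further compounds
F1 | step 6 | (2E,6E)-8-bromo-3,7-dimethylocta-2,6-dien-1-yl acetate | BrC/C(C)=C/CC/C(C)=C/COC(C)=O
F2 | step 6 | (2E,6E,10E)-geranylgeranyl acetate | CC(C)=CCC/C(C)=C/CC/C(C)=C/CC/C(C)=C/COC(C)=O
F3 | step 6 | (5S,9S,10S)-labda-7,13E-dien-15-yl acetate | CC1=CC[C@H]2C(C)(C)CCC[C@]2(C)[C@H]1CC/C(C)=C/COC(C)=O
F4 | step 6 | (5S,9S,10S)-labda-8(17),13E-dien-15-yl acetate | C=C1CC[C@H]2C(C)(C)CCC[C@]2(C)[C@H]1CC/C(C)=C/COC(C)=O
F5 | step 2 | (2E,6E)-8-hydroxy-2,6-dimethylocta-2,6-dienal | O=C/C(C)=C/CC/C(C)=C/CO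
F6 | step 2 | (2E,6E)-8-(tert-butyldiphenylsilyloxy)-2,6-dimethylocta-2,6-dienal | O=C/C(C)=C/CC/C(C)=C/CO[Si](c1ccccc1)(c1ccccc1)C(C)(C)C
F7 | step 2 | racemic (2E,6E,10E)-1-(tert-butyldiphenylsilyloxy)-3,7,11,15-tetramethylhexadeca-2,6,10,14-tetraen-8-ol | CC(C)=CCC/C(C)=C/CC(O)/C(C)=C/CC/C(C)=C/CO[Si](c1ccccc1)(c1ccccc1)C(C)(C)C
F8 | step 2 | racemic (2E,6E,10E)-3,7,11,15-tetramethylhexadeca-2,6,10,14-tetraene-1,8-diol | CC(C)=CCC/C(C)=C/CC(O)/C(C)=C/CC/C(C)=C/CO
F9 | step 7 | (5S,7S,8R,9R,10S)-labd-13E-ene-7,8,15-triol | O[C@H]1C[C@H]2C(C)(C)CCC[C@]2(C)[C@@H](CC/C(C)=C/CO)[C@@]1(C)O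
F10 | step 7 | (5S,7S,8R,9R,10S)-15-(tert-butyldimethylsilyloxy)labd-13E-ene-7,8-diol | O[C@H]1C[C@H]2C(C)(C)CCC[C@]2(C)[C@@H](CC/C(C)=C/CO[Si](C)(C)C(C)(C)C)[C@@]1(C)O
F11 | step 7 | (5S,7S,8R,9R,10S)-7-acetoxy-15-(tert-butyldimethylsilyloxy)labd-13E-en-8-ol | CC(=O)O[C@H]1C[C@H]2C(C)(C)CCC[C@]2(C)[C@@H](CC/C(C)=C/CO[Si](C)(C)C(C)(C)C)[C@@]1(C)O
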